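**Retrosynthetic overview**

1. The target is a trans-(2S,3S)-1,4-benzodioxane, numbered O1–C2(aryl)–C3(CH2OH)–O4, fused to ring A (the gallate-derived benzene ring), which carries an (E)-3,5-dihydroxystyryl group. The stilbene C=C is cut first: Horner–Wadsworth–Emmons olefination of a ring A aldehyde with a MOM-protected 3,5-dihydroxybenzylphosphonate.
2. The strategy rests on two features. C2 bears a 4-hydroxy-3,5-dimethoxyphenyl group and is therefore a latent para-quinone methide carbon. O4 is the central oxygen of ring A, so once it carries C3 the two flanking ring A hydroxyls are equivalent.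
3. Key disconnection: the O1–C2 bond, formed by acid-catalysed quinone methide oxa-Michael cyclisation of an acyclic aryl glycerol beta-aryl ether. C2 is set thermodynamically against the fixed C3.
4. The C2–C3 bond of the acyclic precursor comes from an Evans syn aldol between a ring A aryloxyacetyl imide and O-benzyl syringaldehyde, which fixes C3. The O4–CH2 bond comes from alkylation of methyl gallate at its most acidic, central hydroxyl.
5. Ring order: the three benzene rings are bought; the dioxane ring is the only ring built (step 8).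

Key step: step 8

Assumption: the locants O1, C2 (aryl), C3 (CH2OH), O4 and ring A positions 5 (OH) and 7 (carbon substituent) are used for every benzodioxane in the route, also where systematic numbering would run the other way.

**Route**

Step 1
Reactants: 1 methyl gallate (methyl 3,4,5-trihydroxybenzoate)
Product: 2 methyl 4-(2-tert-butoxy-2-oxoethoxy)-3,5-dihydroxybenzoate
Conditions: BrCH2CO2t-Bu (1.0 equiv), KHCO3 (1.5 equiv), DMF, rt to 40 °C
Reagents that add atoms: tert-butyl bromoacetate, CC(C)(C)OC(=O)CBr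
Why: Williamson etherification in which the weak base should ionise only the 4-hydroxyl (the most acidic, para to the ester), so that the single equivalent of bromoacetate ends up on the central oxygen (future O4) and the product stays symmetric; the tert-butyl ester resists lactonisation by the flank phenols.

Step 2
Reactants: 2 methyl 4-(2-tert-butoxy-2-oxoethoxy)-3,5-dihydroxybenzoate
Product: 3 methyl 3,5-bis(benzyloxy)-4-(2-tert-butoxy-2-oxoethoxy)benzoate
Conditions: BnBr (2.4 equiv), K2CO3 (3 equiv), DMF, rt to 50 °C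
Reagents that add atoms: benzyl bromide, BrCc1ccccc1
Why: Williamson etherification of both flank phenols, which would otherwise lactonise onto the imide of step 4 and consume the boron reagent of step 5; benzyl is removable later by hydrogenolysis.

Step 3
Reactants: 3 methyl 3,5-bis(benzyloxy)-4-(2-tert-butoxy-2-oxoethoxy)benzoate
Product: 4 2-[2,6-bis(benzyloxy)-4-(methoxycarbonyl)phenoxy]acetic acid
Conditions: TFA/CH2Cl2 (1:3), 0 °C to rt
Reagents that add atoms: none
Why: Acidolysis of the tert-butyl ester with loss of isobutene, under which the methyl benzoate and the aryl benzyl ethers should be untouched.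

Step 4
Reactants: 4 2-[2,6-bis(benzyloxy)-4-(methoxycarbonyl)phenoxy]acetic acid; 5 (R)-4-benzyl-1,3-oxazolidin-2-one
Product: 7 methyl 3,5-bis(benzyloxy)-4-{2-[(4R)-4-benzyl-2-oxo-1,3-oxazolidin-3-yl]-2-oxoethoxy}benzoate, via mixed pivalic anhydride 6 (not isolated)
Conditions: t-BuCOCl, Et3N, THF, −20 °C; then 5, LiCl, −20 °C to rt
Reagents that add atoms: none
Why: N-acylation of the oxazolidinone through a mixed anhydride under LiCl/Et3N activation, with attack expected at the less hindered aryloxyacetyl carbonyl of 6.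

Step 5
Reactants: 7 methyl 3,5-bis(benzyloxy)-4-{2-[(4R)-4-benzyl-2-oxo-1,3-oxazolidin-3-yl]-2-oxoethoxy}benzoate; 8 4-(benzyloxy)-3,5-dimethoxybenzaldehyde
Product: 11 methyl 3,5-bis(benzyloxy)-4-{[(1S,2R)-1-[4-(benzyloxy)-3,5-dimethoxyphenyl]-3-[(4R)-4-benzyl-2-oxo-1,3-oxazolidin-3-yl]-1-hydroxy-3-oxopropan-2-yl]oxy}benzoate, via boron Z-enolate 9 (not isolated), via boron aldolate 10 (not isolated)
Conditions: n-Bu2BOTf, i-Pr2NEt, CH2Cl2, −78 to 0 °C; then 8, −78 to 0 °C; pH 7 buffer, MeOH, H2O2, 0 °C
Reagents that add atoms: none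
Why: Evans syn aldol reaction in which the Z boron enolate reacts through a closed Zimmerman–Traxler chair on the face away from the benzyl group of the (R)-auxiliary, which should set the aryloxy carbon (future C3) as R in this adduct and the carbinol carbon as S; minor diastereomers can be removed by chromatography while the auxiliary is still attached.

Step 6
Reactants: 11 the syn aldol adduct
Product: 12 methyl 3,5-bis(benzyloxy)-4-{[(1S,2S)-1-[4-(benzyloxy)-3,5-dimethoxyphenyl]-1,3-dihydroxypropan-2-yl]oxy}benzoate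
Conditions: NaBH4, THF/H2O (4:1), 0 °C to rt
Reagents that add atoms: none
Why: Reductive cleavage of the N-acyloxazolidinone, in which borohydride attacks the activated imide carbonyl and spares the electron-rich methyl benzoate; no stereocentre is touched (the aryloxy carbon becomes S only through a change of substituent priority) and auxiliary 5 is recovered.

Step 7
Reactants: 12 the tribenzyl diol
Product: 13 methyl 4-{[(1S,2S)-1,3-dihydroxy-1-(4-hydroxy-3,5-dimethoxyphenyl)propan-2-yl]oxy}-3,5-dihydroxybenzoate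
Conditions: H2 (1 atm), Pd/C (10 wt% Pd), EtOAc/MeOH, rt
Reagents that add atoms: none
Why: Catalytic hydrogenolysis of the three aryl benzyl ethers under neutral conditions, under which the secondary benzylic alcohol of aryl glycerol aryl ethers is known to persist.

Step 8
Reactants: 13 methyl 4-{[(1S,2S)-1,3-dihydroxy-1-(4-hydroxy-3,5-dimethoxyphenyl)propan-2-yl]oxy}-3,5-dihydroxybenzoate
Product: 15 methyl (2S,3S)-5-hydroxy-3-(hydroxymethyl)-2-(4-hydroxy-3,5-dimethoxyphenyl)-2,3-dihydro-1,4-benzodioxine-7-carboxylate, via para-quinone methide 14 (not isolated)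
Conditions: TsOH·H2O (0.2 equiv), MeCN (0.02 M), 50–60 °C
Reagents that add atoms: none
Why: Protonation of the benzylic C2 hydroxyl and loss of water, pushed by the para hydroxyl of the 4-hydroxy-3,5-dimethoxyphenyl ring, should give para-quinone methide 14, and one of the two equivalent flank phenols of ring A then adds to its exocyclic carbon in an oxa-Michael reaction that restores aromaticity. The closest known reaction type is the acid-mediated cyclisation of aryl glycerol beta-aryl ethers to trans-2-aryl-3-hydroxymethyl-1,4-benzodioxane neolignans. The dioxane ring closes in a 6-exo-trig mode by formation of the O1–C2 bond. C2 is set under thermodynamic control, because the addition is reversible under the acid and either C2 epimer should funnel to the trans isomer with aryl and CH2OH both pseudo-equatorial, the reference being the fixed (S)-C3, which is not benzylic and should keep its configuration. The step needs the intramolecular phenol to trap 14 faster than beta-proton loss to an enol ether or loss of formaldehyde, which the six-membered geometry, catalytic acid and moderate temperature should secure; there is no regiochemical question on ring A because O4 is the central oxygen and the two flanking hydroxyls are equivalent.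

Step 9
Reactants: 15 methyl (2S,3S)-5-hydroxy-3-(hydroxymethyl)-2-(4-hydroxy-3,5-dimethoxyphenyl)-2,3-dihydro-1,4-benzodioxine-7-carboxylate
Product: 16 methyl (2S,3S)-2-[3,5-dimethoxy-4-(methoxymethoxy)phenyl]-3-(hydroxymethyl)-5-(methoxymethoxy)-2,3-dihydro-1,4-benzodioxine-7-carboxylate
Conditions: MOMCl (2.3 equiv), K2CO3, acetone, 0 °C to rt
Reagents that add atoms: chloromethyl methyl ether, COCCl
Why: O-alkylation of the two phenoxides formed by K2CO3, with the un-ionised primary alcohol expected to stay free; capping the 4-hydroxyl of the C2 aryl group also switches off quinone methide formation in the basic steps that follow.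

Step 10
Reactants: 16 the bis-MOM ester
Product: 17 [(2S,3S)-2-[3,5-dimethoxy-4-(methoxymethoxy)phenyl]-5-(methoxymethoxy)-2,3-dihydro-1,4-benzodioxine-3,7-diyl]dimethanol
Conditions: LiAlH4, THF, 0 °C
Reagents that add atoms: none
Why: Hydride reduction of the methyl ester to the benzylic alcohol, to which acetals, aryl ethers and both stereocentres are inert.

Step 11
Reactants: 17 the diol
Product: 18 (2S,3S)-2-[3,5-dimethoxy-4-(methoxymethoxy)phenyl]-3-(hydroxymethyl)-5-(methoxymethoxy)-2,3-dihydro-1,4-benzodioxine-7-carbaldehyde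
Conditions: MnO2 (activated, excess), CH2Cl2, rt
Reagents that add atoms: none
Why: MnO2 oxidises benzylic alcohols selectively, so the ring A carbinol should go to the aldehyde while the aliphatic CH2OH at C3 is left alone.

Step 12
Reactants: 19 methyl 3,5-dihydroxybenzoate
Product: 20 methyl 3,5-bis(methoxymethoxy)benzoate
Conditions: MOMCl, i-Pr2NEt, CH2Cl2, 0 °C to rt
Reagents that add atoms: chloromethyl methyl ether, COCCl
Why: O-alkylation of both phenols gives base-stable acetal protection that comes off together with the other MOM groups in the last step.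

Step 13
Reactants: 20 methyl 3,5-bis(methoxymethoxy)benzoate
Product: 21 [3,5-bis(methoxymethoxy)phenyl]methanol
Conditions: LiAlH4, THF, 0 °C
Reagents that add atoms: none
Why: Standard hydride reduction of the ester to the benzyl alcohol.

Step 14
Reactants: 21 [3,5-bis(methoxymethoxy)phenyl]methanol
Product: 22 1-(bromomethyl)-3,5-bis(methoxymethoxy)benzene
Conditions: CBr4, PPh3, CH2Cl2, 0 °C
Reagents that add atoms: carbon tetrabromide, BrC(Br)(Br)Br
Why: Appel reaction converts the benzylic alcohol to the bromide under neutral conditions that the acid-labile MOM ethers tolerate.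

Step 15
Reactants: 22 1-(bromomethyl)-3,5-bis(methoxymethoxy)benzene
Product: 23 diethyl [3,5-bis(methoxymethoxy)benzyl]phosphonate
Conditions: P(OEt)3 (neat), 130 °C
Reagents that add atoms: triethyl phosphite, CCOP(OCC)OCC
Why: Michaelis–Arbuzov reaction of a reactive benzylic bromide.

Step 16
Reactants: 18 the ring A aldehyde; 23 diethyl [3,5-bis(methoxymethoxy)benzyl]phosphonate
Product: 25 [(2S,3S)-7-{(E)-2-[3,5-bis(methoxymethoxy)phenyl]ethenyl}-2-[3,5-dimethoxy-4-(methoxymethoxy)phenyl]-5-(methoxymethoxy)-2,3-dihydro-1,4-benzodioxin-3-yl]methanol, via sodium phosphonate carbanion 24 (not isolated)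
Conditions: 23 (2 equiv), NaH (3 equiv), THF, 0 °C; then 18, 0 °C to rt
Reagents that add atoms: none
Why: Horner–Wadsworth–Emmons olefination of an aryl aldehyde with a benzylphosphonate anion, whose reversible addition and syn elimination favour the E stilbene; the extra base covers the free hydroxyl and no stereocentre is acidic enough to be affected.

Step 17
Reactants: 25 the tetra-MOM stilbene
Product: 26 5-{(E)-2-[(2S,3S)-5-hydroxy-3-(hydroxymethyl)-2-(4-hydroxy-3,5-dimethoxyphenyl)-2,3-dihydro-1,4-benzodioxin-7-yl]ethenyl}benzene-1,3-diol (CNP0319597.1)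
Conditions: HCl (1 M) in MeOH/THF, rt to 40 °C, under N2
Reagents that add atoms: none
Why: Acid-catalysed methanolysis of the four aryl MOM acetals; since only aryl acetals have to be cleaved, dilute acid near room temperature should suffice and spare the stilbene and the benzylic C2–O1 bond.

**Compound list**

1 | methyl gallate (methyl 3,4,5-trihydroxybenzoate) | COC(=O)c1cc(O)c(O)c(O)c1 | starting material
2 | methyl 4-(2-tert-butoxy-2-oxoethoxy)-3,5-dihydroxybenzoate | COC(=O)c1cc(O)c(OCC(=O)OC(C)(C)C)c(O)c1 | intermediate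
3 | methyl 3,5-bis(benzyloxy)-4-(2-tert-butoxy-2-oxoethoxy)benzoate | COC(=O)c1cc(OCc2ccccc2)c(OCC(=O)OC(C)(C)C)c(OCc2ccccc2)c1 | intermediate
4 | 2-[2,6-bis(benzyloxy)-4-(methoxycarbonyl)phenoxy]acetic acid | COC(=O)c1cc(OCc2ccccc2)c(OCC(=O)O)c(OCc2ccccc2)c1 | intermediate
5 | (R)-4-benzyl-1,3-oxazolidin-2-one | O=C1N[C@H](Cc2ccccc2)CO1 | starting material
6 | mixed pivalic anhydride of acid 4 (forms in the flask) | COC(=O)c1cc(OCc2ccccc2)c(OCC(=O)OC(=O)C(C)(C)C)c(OCc2ccccc2)c1 | intermediate
7 | methyl 3,5-bis(benzyloxy)-4-{2-[(4R)-4-benzyl-2-oxo-1,3-oxazolidin-3-yl]-2-oxoethoxy}benzoate | COC(=O)c1cc(OCc2ccccc2)c(OCC(=O)N2[C@H](Cc3ccccc3)COC2=O)c(OCc2ccccc2)c1 | intermediate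
8 | 4-(benzyloxy)-3,5-dimethoxybenzaldehyde | COc1cc(C=O)cc(OC)c1OCc1ccccc1 | starting material
9 | di-n-butylboron Z-enolate of imide 7 (forms in the flask) | COC(=O)c1cc(OCc2ccccc2)c(O/C=C(\OB(CCCC)CCCC)N2[C@H](Cc3ccccc3)COC2=O)c(OCc2ccccc2)c1 | intermediate
10 | di-n-butylboron aldolate of adduct 11 (forms in the flask) | COc1cc([C@H](OB(CCCC)CCCC)[C@@H](Oc2c(OCc3ccccc3)cc(C(=O)OC)cc2OCc2ccccc2)C(=O)N2[C@H](Cc3ccccc3)COC2=O)cc(OC)c1OCc1ccccc1 | intermediate
11 | methyl 3,5-bis(benzyloxy)-4-{[(1S,2R)-1-[4-(benzyloxy)-3,5-dimethoxyphenyl]-3-[(4R)-4-benzyl-2-oxo-1,3-oxazolidin-3-yl]-1-hydroxy-3-oxopropan-2-yl]oxy}benzoate (Evans syn adduct) | COc1cc([C@H](O)[C@@H](Oc2c(OCc3ccccc3)cc(C(=O)OC)cc2OCc2ccccc2)C(=O)N2[C@H](Cc3ccccc3)COC2=O)cc(OC)c1OCc1ccccc1 | intermediate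
12 | methyl 3,5-bis(benzyloxy)-4-{[(1S,2S)-1-[4-(benzyloxy)-3,5-dimethoxyphenyl]-1,3-dihydroxypropan-2-yl]oxy}benzoate | COc1cc([C@H](O)[C@@H](Oc2c(OCc3ccccc3)cc(C(=O)OC)cc2OCc2ccccc2)CO)cc(OC)c1OCc1ccccc1 | intermediate
13 | methyl 4-{[(1S,2S)-1,3-dihydroxy-1-(4-hydroxy-3,5-dimethoxyphenyl)propan-2-yl]oxy}-3,5-dihydroxybenzoate (key-step precursor) | COc1cc([C@H](O)[C@@H](Oc2c(O)cc(C(=O)OC)cc2O)CO)cc(OC)c1O | intermediate
14 | para-quinone methide, methyl 4-{[(2R)-1-(3,5-dimethoxy-4-oxocyclohexa-2,5-dien-1-ylidene)-3-hydroxypropan-2-yl]oxy}-3,5-dihydroxybenzoate (same spatial arrangement at C3 as in 13; forms in the flask) | COC1=CC(=C[C@@H](Oc2c(O)cc(C(=O)OC)cc2O)CO)C=C(OC)C1=O | intermediate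
15 | methyl (2S,3S)-5-hydroxy-3-(hydroxymethyl)-2-(4-hydroxy-3,5-dimethoxyphenyl)-2,3-dihydro-1,4-benzodioxine-7-carboxylate (trans; key-step product) | COc1cc([C@@H]2Oc3cc(C(=O)OC)cc(O)c3O[C@H]2CO)cc(OC)c1O | intermediate
16 | methyl (2S,3S)-2-[3,5-dimethoxy-4-(methoxymethoxy)phenyl]-3-(hydroxymethyl)-5-(methoxymethoxy)-2,3-dihydro-1,4-benzodioxine-7-carboxylate | COc1cc([C@@H]2Oc3cc(C(=O)OC)cc(OCOC)c3O[C@H]2CO)cc(OC)c1OCOC | intermediate
17 | [(2S,3S)-2-[3,5-dimethoxy-4-(methoxymethoxy)phenyl]-5-(methoxymethoxy)-2,3-dihydro-1,4-benzodioxine-3,7-diyl]dimethanol | COc1cc([C@@H]2Oc3cc(CO)cc(OCOC)c3O[C@H]2CO)cc(OC)c1OCOC | intermediate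
18 | (2S,3S)-2-[3,5-dimethoxy-4-(methoxymethoxy)phenyl]-3-(hydroxymethyl)-5-(methoxymethoxy)-2,3-dihydro-1,4-benzodioxine-7-carbaldehyde | COc1cc([C@@H]2Oc3cc(C=O)cc(OCOC)c3O[C@H]2CO)cc(OC)c1OCOC | intermediate
19 | methyl 3,5-dihydroxybenzoate | COC(=O)c1cc(O)cc(O)c1 | starting material
20 | methyl 3,5-bis(methoxymethoxy)benzoate | COCOc1cc(OCOC)cc(C(=O)OC)c1 | intermediate
21 | [3,5-bis(methoxymethoxy)phenyl]methanol | COCOc1cc(CO)cc(OCOC)c1 | intermediate
22 | 1-(bromomethyl)-3,5-bis(methoxymethoxy)benzene | COCOc1cc(CBr)cc(OCOC)c1 | intermediate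
23 | diethyl [3,5-bis(methoxymethoxy)benzyl]phosphonate | CCOP(=O)(Cc1cc(OCOC)cc(OCOC)c1)OCC | intermediate
24 | sodium salt of the benzylic carbanion of phosphonate 23 (forms in the flask) | CCOP(=O)([CH-]c1cc(OCOC)cc(OCOC)c1)OCC.[Na+] | intermediate
25 | [(2S,3S)-7-{(E)-2-[3,5-bis(methoxymethoxy)phenyl]ethenyl}-2-[3,5-dimethoxy-4-(methoxymethoxy)phenyl]-5-(methoxymethoxy)-2,3-dihydro-1,4-benzodioxin-3-yl]methanol | COc1cc([C@@H]2Oc3cc(/C=C/c4cc(OCOC)cc(OCOC)c4)cc(OCOC)c3O[C@H]2CO)cc(OC)c1OCOC | intermediate
26 | 5-{(E)-2-[(2S,3S)-5-hydroxy-3-(hydroxymethyl)-2-(4-hydroxy-3,5-dimethoxyphenyl)-2,3-dihydro-1,4-benzodioxin-7-yl]ethenyl}benzene-1,3-diol (CNP0319597.1) | COc1cc([C@@H]2Oc3cc(/C=C/c4cc(O)cc(O)c4)cc(O)c3O[C@H]2CO)cc(OC)c1O | target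

**Step count**

Total: 17 steps. Longest linear sequence: 13 steps (steps 1–11, 16 and 17, from methyl gallate); the phosphonate branch is steps 12–15.

**Steps most likely to fail**

Step 8 (key cyclisation). Quinone methide 14 may be diverted before the flank phenol closes the ring: by intermolecular trapping to oligomers, by beta-proton loss to an enol ether (which would also erase C3), or by loss of formaldehyde. The equilibration at C2 may also stop short of the trans isomer. The fallback sets out from 13 and generates the quinone methide without acid. Bromotrimethylsilane in CH2Cl2 at 0 °C should exchange the benzylic hydroxyl for bromide and give methyl 4-{[(2S)-1-bromo-3-hydroxy-1-(4-hydroxy-3,5-dimethoxyphenyl)propan-2-yl]oxy}-3,5-dihydroxybenzoate F1 (C1 epimers; silylated hydroxyls are freed on work-up). Shaking with aqueous NaHCO3 should eliminate HBr through the free para hydroxyl to give 14, which a flank phenoxide traps. Warming with K2CO3 in DMF then equilibrates C2 by base-induced reopening to 14, and the sequence comes back to the route at 15.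

Step 1 (mono-alkylation of methyl gallate). Alkylation may spread to a flank hydroxyl or go on to di- and tri-ethers, because the acidity gap between the 4-hydroxyl and the 3/5-hydroxyls is the only control. The fallback sets out from 1 and masks the flank oxygens first. Ac2O/pyridine gives methyl 3,4,5-triacetoxybenzoate F2. K2CO3, KI and tert-butyl bromoacetate in refluxing acetone should cleave only the acetate para to the ester (the best phenoxide leaving group) and alkylate that phenoxide in situ, giving methyl 3,5-diacetoxy-4-(2-tert-butoxy-2-oxoethoxy)benzoate F3. Catalytic K2CO3 in MeOH at 0 °C removes the two aryl acetates, and the sequence comes back to the route at 2.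

Step 16 (olefination with a free hydroxymethyl group). The C3 alkoxide formed under the basic conditions may stall the olefination by aggregation, consume aldehyde by hemiacetal formation or hydride transfer, or attack ring A at the carbon para to the formyl group (Smiles-type aryl migration). The fallback sets out from 18 and masks the alcohol. TBSCl/imidazole in DMF gives (2S,3S)-3-{[(tert-butyldimethylsilyl)oxy]methyl}-2-[3,5-dimethoxy-4-(methoxymethoxy)phenyl]-5-(methoxymethoxy)-2,3-dihydro-1,4-benzodioxine-7-carbaldehyde F4. Olefination with carbanion 24 (from 23 and NaH, THF) gives the silylated (E)-stilbene, tert-butyl{[(2S,3S)-7-{(E)-2-[3,5-bis(methoxymethoxy)phenyl]ethenyl}-2-[3,5-dimethoxy-4-(methoxymethoxy)phenyl]-5-(methoxymethoxy)-2,3-dihydro-1,4-benzodioxin-3-yl]methoxy}dimethylsilane F5. The dilute HCl/MeOH of step 17 then removes the primary silyl ether together with the four MOM groups, and the sequence comes back to the route at 26.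

**Further compounds**

F1 | step 8 | methyl 4-{[(2S)-1-bromo-3-hydroxy-1-(4-hydroxy-3,5-dimethoxyphenyl)propan-2-yl]oxy}-3,5-dihydroxybenzoate (C1 epimers) | COc1cc(C(Br)[C@@H](Oc2c(O)cc(C(=O)OC)cc2O)CO)cc(OC)c1O
F2 | step 1 | methyl 3,4,5-triacetoxybenzoate | COC(=O)c1cc(OC(C)=O)c(OC(C)=O)c(OC(C)=O)c1
F3 | step 1 | methyl 3,5-diacetoxy-4-(2-tert-butoxy-2-oxoethoxy)benzoate | COC(=O)c1cc(OC(C)=O)c(OCC(=O)OC(C)(C)C)c(OC(C)=O)c1
F4 | step 16 | (2S,3S)-3-{[(tert-butyldimethylsilyl)oxy]methyl}-2-[3,5-dimethoxy-4-(methoxymethoxy)phenyl]-5-(methoxymethoxy)-2,3-dihydro-1,4-benzodioxine-7-carbaldehyde | COc1cc([C@@H]2Oc3cc(C=O)cc(OCOC)c3O[C@H]2CO[Si](C)(C)C(C)(C)C)cc(OC)c1OCOC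
F5 | step 16 | tert-butyl{[(2S,3S)-7-{(E)-2-[3,5-bis(methoxymethoxy)phenyl]ethenyl}-2-[3,5-dimethoxy-4-(methoxymethoxy)phenyl]-5-(methoxymethoxy)-2,3-dihydro-1,4-benzodioxin-3-yl]methoxy}dimethylsilane | COc1cc([C@@H]2Oc3cc(/C=C/c4cc(OCOC)cc(OCOC)c4)cc(OCOC)c3O[C@H]2CO[Si](C)(C)C(C)(C)C)cc(OC)c1OCOC
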